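The route rests on cutting the C1'–O7 ether bond between the side chain and the benzene ring of the coumarin. The key step exploits the pair of hydroxyls at C2' (secondary, R) and C3' (tertiary, R) next to that aryl ether, beside an untouched C6'=C7' alkene. Such a diol arises when the oxirane of nerol-derived epoxynerol shifts from C2'–C3' to C1'–C2', inverting C2', and a phenoxide then attacks C1'. In one flask this makes the ether bond and carries both stereocenters over from a single asymmetric epoxidation. The partners are isofraxidin (7-hydroxy-6,8-dimethoxycoumarin) as its potassium phenoxide, built from syringaldehyde, and (2S,3R)-2,3-epoxynerol.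

Key step: step 5

Remark: side-chain atoms are numbered C1' (OCH2) to C8'; in the epoxy alcohols the same carbons are C1 to C8.

Step 1
Reactants: 1 syringaldehyde (4-hydroxy-3,5-dimethoxybenzaldehyde)
Product: 2 2-bromo-4-hydroxy-3,5-dimethoxybenzaldehyde
Conditions: Br2 (1.05 equiv), NaOAc (1.2 equiv), AcOH, 15–20 °C
Reagents that add atoms: bromine, BrBr
Why: Electrophilic aromatic bromination: C2 (the same as C6) is the only free ring position that both methoxy groups activate, one from ortho and one from para, and the buffered, water-free medium together with a single equivalent of bromine should hold back ipso attack at the formyl-bearing carbon and a second bromination.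

Step 2
Reactants: 2 2-bromo-4-hydroxy-3,5-dimethoxybenzaldehyde
Product: 3 2,4-dihydroxy-3,5-dimethoxybenzaldehyde
Conditions: NaOH (aq, 3 M, 8 equiv), Cu powder (10 mol %), reflux, N2; then aq HCl to pH 2
Reagents that add atoms: sodium hydroxide, [Na+].[OH-]
Why: Ullmann-type copper-catalysed hydroxylation of an aryl bromide, helped by the ortho formyl group; in the alkali the C4 phenoxide protects itself and makes the aldehyde a vinylogous carboxylate that should not undergo Cannizzaro disproportionation, and the new oxygen is the one that later becomes the ring oxygen of the lactone.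

Step 3
Reactants: 3 2,4-dihydroxy-3,5-dimethoxybenzaldehyde; 4 ethyl (triphenylphosphoranylidene)acetate
Product: 6 isofraxidin (7-hydroxy-6,8-dimethoxycoumarin), via ethyl E-cinnamate 5 (not isolated)
Conditions: 4 (1.3 equiv), N,N-diethylaniline, reflux (about 215 °C), N2
Reagents that add atoms: none
Why: Wittig olefination by the stabilised ylide gives the cinnamate 5, mainly E, which at the boiling point of N,N-diethylaniline should isomerise about the double bond and lactonise through the C2 hydroxyl with loss of ethanol (6-exo-trig acyl substitution), closing the pyranone ring; free phenols are tolerated in this classical coumarin synthesis from salicylaldehydes.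

Step 4
Reactants: 7 nerol
Product: 8 (2S,3R)-2,3-epoxynerol
Conditions: Ti(OiPr)4 (10 mol %), L-(+)-diethyl tartrate (12 mol %), tBuOOH (anhydrous, in decane, 1.5 equiv), 4 Å molecular sieves, CH2Cl2, −20 °C
Reagents that add atoms: tert-butyl hydroperoxide, CC(C)(C)OO
Why: Sharpless asymmetric epoxidation: the allylic hydroxyl binds to the titanium tartrate catalyst, so that only the C2=C3 alkene is oxidised while C6=C7 is left, the Z geometry fixes the cis relation of the CH2OH group and the homoprenyl chain, and the L-(+)-tartrate should direct the oxygen to the face that makes C2 (S) and C3 (R), as is the rule for Z-allylic alcohols.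

Step 5
Reactants: 6 isofraxidin; 8 (2S,3R)-2,3-epoxynerol
Product: 10 target, via terminal epoxide Payne isomer 9 (not isolated)
Conditions: 6 (1.3 equiv), KOtBu (1.5 equiv), tBuOH, 40 °C; then 8 (1.0 equiv), 80 °C, N2; then cold aq HCl to pH 3
Reagents that add atoms: none
Why: The small excess of tert-butoxide over the phenol turns part of 8 into its C1 alkoxide, which attacks C2 from the side opposite the oxirane oxygen (intramolecular SN2, Payne rearrangement) and gives the terminal epoxide 9 as its C3 alkoxide in a fast, unfavourable equilibrium; the C7 phenoxide of 6 then opens 9 irreversibly at the unsubstituted C1', so that the equilibrium is drawn over to 10 (Curtin–Hammett situation), and the acidic work-up protonates the alkoxides and recloses any lactone that has been opened. The closest known reaction type is the Payne rearrangement–opening of 2,3-epoxy alcohols at C1 by thiolates or hydroxide in basic medium, of which capture by an aryloxide is a variant with a weaker oxygen nucleophile. No ring of the product is closed: the C1–C2 oxirane of 9 forms by 3-exo-tet displacement and is opened again in the same flask. C3' keeps the C–O bond made in step 4 and is not touched, and C2' is set by the stereospecific inversion of the migration, so that (2S,3R) in 8 should become (2'R,3'R) in 10, with the former hydroxyl oxygen of nerol on C2'. Attack at C1' of 9 rather than at C2 or C3 of 8 is secured by substitution (a primary carbon against a tertiary one and one flanked by a fully substituted carbon); attack through O7 with the lactone intact is secured by the 7-oxido group, which makes the pyranone a vinylogous carboxylate, by the bulk of tert-butoxide, and by the absence of hydroxide, which would free a second phenoxide at C8a. The C6'=C7' alkene is inert to base, and the phenoxide is kept in excess so that capture outruns self-condensation of the epoxy alkoxide; unreacted 6 is washed out with aqueous Na2CO3.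

Compound list
1 | syringaldehyde (4-hydroxy-3,5-dimethoxybenzaldehyde) | COc1cc(C=O)cc(OC)c1O | starting material
2 | 2-bromo-4-hydroxy-3,5-dimethoxybenzaldehyde | COc1cc(C=O)c(Br)c(OC)c1O | intermediate
3 | 2,4-dihydroxy-3,5-dimethoxybenzaldehyde | COc1cc(C=O)c(O)c(OC)c1O | intermediate
4 | ethyl (triphenylphosphoranylidene)acetate | CCOC(=O)C=P(c1ccccc1)(c1ccccc1)c1ccccc1 | starting material
5 | ethyl (E)-3-(2,4-dihydroxy-3,5-dimethoxyphenyl)prop-2-enoate | CCOC(=O)/C=C/c1cc(OC)c(O)c(OC)c1O | intermediate
6 | isofraxidin (7-hydroxy-6,8-dimethoxy-2H-chromen-2-one) | COc1cc2ccc(=O)oc2c(OC)c1O | intermediate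
7 | nerol ((2Z)-3,7-dimethylocta-2,6-dien-1-ol) | OC/C=C(C)\CCC=C(C)C | starting material
8 | (2S,3R)-2,3-epoxynerol, [(2S,3R)-3-methyl-3-(4-methylpent-3-en-1-yl)oxiran-2-yl]methanol | OC[C@@H]1O[C@]1(C)CCC=C(C)C | intermediate
9 | (2R,3R)-1,2-epoxy-3,7-dimethyloct-6-en-3-ol, (2R)-6-methyl-2-[(2R)-oxiran-2-yl]hept-5-en-2-ol | C1O[C@H]1[C@](C)(O)CCC=C(C)C | intermediate
10 | 7-{[(2R,3R)-2,3-dihydroxy-3,7-dimethyloct-6-en-1-yl]oxy}-6,8-dimethoxy-2H-chromen-2-one | COc1cc2ccc(=O)oc2c(OC)c1OC[C@@H](O)[C@](C)(O)CCC=C(C)C | target

Total step count: 5 steps.
Longest linear sequence: 4 steps (steps 1, 2, 3 and 5, from compound 1 to compound 10); the epoxide arm is one step (step 4) before the convergent step.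

Steps most likely to fail

Step 5. Capture of the terminal epoxide by the hindered, weakly nucleophilic phenoxide may be slower than base-driven self-condensation of the epoxy alkoxide, or than alkoxide attack on the lactone of the product once the phenoxide is used up. The fallback sets out from compound 8. A Payne rearrangement–opening with hydroxide (aq NaOH, tBuOH, reflux), established for 2,3-epoxy alcohols, should give (2R,3R)-3,7-dimethyloct-6-ene-1,2,3-triol F1 by the same inversion at C2. Selective sulfonylation of the primary hydroxyl (TsCl, Et3N, catalytic Bu2SnO, CH2Cl2, 0 °C) should give (2R,3R)-2,3-dihydroxy-3,7-dimethyloct-6-en-1-yl 4-methylbenzenesulfonate F2. Alkylation of compound 6 with F2 under K2CO3 in DMF at 70 °C comes back to the route at compound 10; the hydroxy tosylate either closes to 9 or is displaced directly, and the phenoxide enters at C1 in both cases. In this variant the coumarin never meets a strong alkoxide.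

Step 2. Copper insertion at the bromide flanked by formyl and methoxy may be slow, so that hydrodebromination or oxidative degradation of the electron-rich phenoxide takes over during the long heating. The fallback sets out from compound 2. Miyaura borylation (B2pin2, PdCl2(dppf), KOAc, dioxane, 90 °C) should give 4-hydroxy-3,5-dimethoxy-2-(4,4,5,5-tetramethyl-1,3,2-dioxaborolan-2-yl)benzaldehyde F3. Oxidation of the C–B bond with trimethylamine N-oxide (CH2Cl2, room temperature) comes back to the route at compound 3; this oxidant is chosen because alkaline H2O2 would cause Dakin oxidation of the hydroxybenzaldehyde.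

Step 1. Bromine may attack C1 ipso, para to the free hydroxyl, with loss of the formyl group, or the phenol may be oxidised. The fallback sets out from compound 1. Acetylation (Ac2O, pyridine) gives 4-formyl-2,6-dimethoxyphenyl acetate F4. Bromination, now steered only by the two methoxy groups (NBS, MeCN, room temperature, or Br2, AcOH), gives 3-bromo-4-formyl-2,6-dimethoxyphenyl acetate F5. F5 is put as such into the conditions of step 2, where the aqueous NaOH cleaves the acetate while the bromide is exchanged, and the route is rejoined at compound 3.

Further compounds
F1 | step 5 | (2R,3R)-3,7-dimethyloct-6-ene-1,2,3-triol | OC[C@@H](O)[C@](C)(O)CCC=C(C)C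
F2 | step 5 | (2R,3R)-2,3-dihydroxy-3,7-dimethyloct-6-en-1-yl 4-methylbenzenesulfonate | Cc1ccc(cc1)S(=O)(=O)OC[C@@H](O)[C@](C)(O)CCC=C(C)C
F3 | step 2 | 4-hydroxy-3,5-dimethoxy-2-(4,4,5,5-tetramethyl-1,3,2-dioxaborolan-2-yl)benzaldehyde | COc1cc(C=O)c(B2OC(C)(C)C(C)(C)O2)c(OC)c1O
F4 | step 1 | 4-formyl-2,6-dimethoxyphenyl acetate | COc1cc(C=O)cc(OC)c1OC(C)=O
F5 | step 1 | 3-bromo-4-formyl-2,6-dimethoxyphenyl acetate | COc1cc(C=O)c(Br)c(OC)c1OC(C)=O
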